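**Retrosynthetic overview**
1. 22 ⇐ 18: removal of the C1 silyl ether, CBS reduction of the C10 ketone (sets C10), TBS-to-acetate exchange at C16.
2. 18 ⇐ 16: bridging Thorpe–Ziegler closure of C10–C11 (second ring event; closes the seven-membered ring and fixes bridgehead C11).
3. 16 ⇐ 8 + 14: new epoxide/α-bromo acid annulation (first ring, the 1,4-dioxan-2-one; acid O onto C7 with inversion, epoxide O kept on C6 and joined to C11).
4. 8 ⇐ 1 + 5: silylation, SeO2 allylic oxidation, bromide, cyanomethylation, then Shi epoxidation (key asymmetric step, sets C6 and C7).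
5. 14 ⇐ 9 + 10: Z-selective Wittig olefination, then dianion α-bromination.

Convention and assumption: locants C1–C20 follow the diterpenoid chain of the target (C1 = CH2OH, C6 and C7 = ring carbons bearing O, C10 = CHOH, C11 = quaternary bridgehead, C16 = CH2OAc, C20 = lactone C=O); the L-fructose-derived enantiomer of the Shi ketone and the (R)-CBS catalyst are taken as purchasable catalysts.

**Step 1**
Reactants: 1 nerol [(2Z)-3,7-dimethylocta-2,6-dien-1-ol]
Product: 2 neryl TBDPS ether
Conditions: TBDPSCl, imidazole, CH2Cl2, 0 °C to rt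
Reagents that add atoms: tert-butyl(chloro)diphenylsilane CC(C)(C)[Si](Cl)(c1ccccc1)c1ccccc1
Why: Silyl ether formation at the primary allylic alcohol is clean, and the bulky TBDPS group survives every later step and shields the 2,3-alkene.

**Step 2**
Reactants: 2 neryl TBDPS ether
Product: 3 (2E,6Z)-8-[(tert-butyldiphenylsilyl)oxy]-2,6-dimethylocta-2,6-dien-1-ol
Conditions: SeO2 (0.3 equiv), t-BuOOH (3 equiv), salicylic acid (0.1 equiv), CH2Cl2, rt
Reagents that add atoms: tert-butyl hydroperoxide CC(C)(C)OO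
Why: Sharpless SeO2/t-BuOOH allylic oxidation (ene reaction then [2,3]-shift) attacks the more electron-rich terminal alkene at its E-methyl group and gives the E-allylic alcohol.

**Step 3**
Reactants: 3 allylic alcohol
Product: 4 {[(2Z,6E)-8-bromo-3,7-dimethylocta-2,6-dien-1-yl]oxy}(tert-butyl)diphenylsilane
Conditions: CBr4, PPh3, CH2Cl2, 0 °C
Reagents that add atoms: carbon tetrabromide BrC(Br)(Br)Br
Why: Appel bromination converts the primary allylic alcohol to the bromide by SN2 without allylic transposition or loss of alkene geometry.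

**Step 4**
Reactants: 4 allylic bromide; 5 acetonitrile
Product: 7 (4E,8Z)-10-[(tert-butyldiphenylsilyl)oxy]-4,8-dimethyldeca-4,8-dienenitrile, via lithioacetonitrile 6 (not isolated)
Conditions: 5 (3 equiv), n-BuLi (2.8 equiv), THF, −78 °C; then 4, −78 to −20 °C
Reagents that add atoms: none
Why: SN2 alkylation of lithioacetonitrile adds C9–C10 as a nitrile, a carbonyl surrogate that cannot take part in the later epoxide opening as an amide or ester would.

**Step 5**
Reactants: 7 dienyl nitrile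
Product: 8 3-[(2S,3S)-3-{(3Z)-5-[(tert-butyldiphenylsilyl)oxy]-3-methylpent-3-en-1-yl}-2-methyloxiran-2-yl]propanenitrile
Conditions: L-fructose-derived Shi ketone (30 mol%), Oxone (2KHSO5·KHSO4·K2SO4), K2CO3, Bu4NHSO4, MeCN–CH2(OMe)2–aq. Na2B4O7 buffer, 0 °C, stopped near 90% conversion
Reagents that add atoms: potassium peroxymonosulfate [K+].[O-]S(=O)(=O)OO
Why: Shi asymmetric epoxidation, in which the chiral dioxirane attacks the more electron-rich and less hindered 4,5-alkene through a spiro transition state, sets C6 and C7 as (S,S), the first stereocentres of the route, while the alkene next to the silyloxy group is deactivated.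

**Step 6**
Reactants: 9 (4-carboxybutyl)triphenylphosphonium bromide; 10 1-[(tert-butyldimethylsilyl)oxy]propan-2-one
Product: 12 (5Z)-7-[(tert-butyldimethylsilyl)oxy]-6-methylhept-5-enoic acid, via phosphorus ylide 11 (not isolated)
Conditions: NaN(SiMe3)2 (2.05 equiv), THF, 0 °C; then 10, −78 °C to rt; 1 M HCl to pH 4
Reagents that add atoms: none
Why: Wittig olefination of an α-silyloxy ketone by a non-stabilized ylide (Still's Z-selective variant) places the CH2OSi group cis to the chain and gives the Z-trisubstituted alkene.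

**Step 7**
Reactants: 12 heptenoic acid
Product: 14 (5Z)-2-bromo-7-[(tert-butyldimethylsilyl)oxy]-6-methylhept-5-enoic acid (racemic), via dilithium enediolate 13 (not isolated)
Conditions: LiN(iPr)2 (2.2 equiv), THF, −78 to 0 °C; CBr4, −78 °C; 1 M HCl to pH 3
Reagents that add atoms: carbon tetrabromide BrC(Br)(Br)Br
Why: α-Bromination of the carboxylic acid dianion installs the leaving group at C11, and the racemic centre is harmless because it is planarized in step 9.

**Step 8**
Reactants: 8 epoxy nitrile; 14 bromo acid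
Product: 16 3-[(2R,3S,5RS)-5-{(3Z)-5-[(tert-butyldimethylsilyl)oxy]-4-methylpent-3-en-1-yl}-3-{(3Z)-5-[(tert-butyldiphenylsilyl)oxy]-3-methylpent-3-en-1-yl}-2-methyl-6-oxo-1,4-dioxan-2-yl]propanenitrile, via bromo hydroxy ester 15 (not isolated)
Conditions: 14 (1.3 equiv), (PhO)2P(O)OH (10 mol%), toluene, −20 °C to rt; then Ag2O (1.5 equiv), 4 Å sieves, rt, dark
Reagents that add atoms: none
Why: Proposed new method: a one-pot epoxide/α-bromo acid annulation to a 1,4-dioxan-2-one, in which the acid, held in a hydrogen-bonded pair with diphenyl phosphate, should open the protonated trisubstituted epoxide at tertiary C7 with inversion (borderline SN2) while the C6–O bond is kept, and Ag2O then drives a 6-exo-tet Williamson displacement of the α-bromide by the freed secondary hydroxyl under non-basic conditions chosen to outpace acyl migration, so the ester ends on the tertiary and the ether on the secondary oxygen; the closest known reactions are phosphoric acid-catalysed ring opening of epoxides by carboxylic acids and dioxanone synthesis from 1,2-diols and α-halo acids.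

**Step 9**
Reactants: 16 dioxanone nitrile
Product: 18 (1R,5R,9S)-1-{(3Z)-5-[(tert-butyldimethylsilyl)oxy]-4-methylpent-3-en-1-yl}-9-{(3Z)-5-[(tert-butyldiphenylsilyl)oxy]-3-methylpent-3-en-1-yl}-5-methyl-6,8-dioxabicyclo[3.2.2]nonane-2,7-dione, via N-lithio ketimine 17 (not isolated)
Conditions: LiN(SiMe3)2 (1.2 equiv), THF (0.01 M), −78 to −20 °C; then aq. AcOH–NaOAc buffer (pH 5), rt
Reagents that add atoms: water O
Why: Thorpe–Ziegler cyclization, in which the base removes only the lactone α-proton (far more acidic than the protons next to the nitrile), the enolate adds to the tethered nitrile to close the seven-membered ring with the C11 configuration dictated by the C7 bridgehead, and the imine is hydrolysed to the ketone.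

**Step 10**
Reactants: 18 keto lactone
Product: 20 (2Z)-5-[(1R,5R,9S)-9-{(3Z)-5-[(tert-butyldiphenylsilyl)oxy]-3-methylpent-3-en-1-yl}-5-methyl-2,7-dioxo-6,8-dioxabicyclo[3.2.2]nonan-1-yl]-2-methylpent-2-en-1-yl acetate, via primary allylic alcohol 19 (not isolated)
Conditions: PPTS (0.2 equiv), MeOH, rt; evaporate; Ac2O, pyridine, DMAP (cat.), CH2Cl2, 0 °C
Reagents that add atoms: acetic anhydride CC(=O)OC(C)=O
Why: Acid-catalysed methanolysis cleaves the primary TBS ether while the TBDPS ether is inert, and acetylation in the same flask installs the C16 acetate while no other hydroxyl is present.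

**Step 11**
Reactants: 20 keto lactone acetate
Product: 21 (2Z)-5-[(1R,2S,5R,9S)-9-{(3Z)-5-[(tert-butyldiphenylsilyl)oxy]-3-methylpent-3-en-1-yl}-2-hydroxy-5-methyl-7-oxo-6,8-dioxabicyclo[3.2.2]nonan-1-yl]-2-methylpent-2-en-1-yl acetate
Conditions: (R)-2-methyl-CBS-oxazaborolidine (0.5 equiv), catecholborane (1.5 equiv), toluene, −78 to −40 °C; MeOH quench
Reagents that add atoms: none
Why: Corey–Bakshi–Shibata reduction, in which the (R)-oxazaborolidine binds the ketone lone pair anti to the quaternary bridgehead and delivers hydride to the face that gives the (S)-carbinol (OH syn to the lactone bridge), leaves the acetate, lactone and alkenes untouched.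

**Step 12**
Reactants: 21 hydroxy lactone acetate
Product: 22 target CNP0174851.1
Conditions: HF·pyridine, pyridine, THF, 0 °C to rt
Reagents that add atoms: none
Why: Fluoride-mediated desilylation removes the TBDPS ether under buffered conditions that spare the acetate, the bridged lactone and the allylic systems.

**Compound list**
1 | nerol, (2Z)-3,7-dimethylocta-2,6-dien-1-ol | CC(C)=CCC/C(C)=C\CO | starting material
2 | neryl TBDPS ether, tert-butyl{[(2Z)-3,7-dimethylocta-2,6-dien-1-yl]oxy}diphenylsilane | CC(C)=CCC/C(C)=C\CO[Si](c1ccccc1)(c1ccccc1)C(C)(C)C | intermediate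
3 | (2E,6Z)-8-[(tert-butyldiphenylsilyl)oxy]-2,6-dimethylocta-2,6-dien-1-ol | OC/C(C)=C/CC/C(C)=C\CO[Si](c1ccccc1)(c1ccccc1)C(C)(C)C | intermediate
4 | {[(2Z,6E)-8-bromo-3,7-dimethylocta-2,6-dien-1-yl]oxy}(tert-butyl)diphenylsilane | BrC/C(C)=C/CC/C(C)=C\CO[Si](c1ccccc1)(c1ccccc1)C(C)(C)C | intermediate
5 | acetonitrile | CC#N | starting material
6 | lithioacetonitrile (not isolated) | [Li]CC#N | intermediate
7 | (4E,8Z)-10-[(tert-butyldiphenylsilyl)oxy]-4,8-dimethyldeca-4,8-dienenitrile | N#CCC/C(C)=C/CC/C(C)=C\CO[Si](c1ccccc1)(c1ccccc1)C(C)(C)C | intermediate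
8 | 3-[(2S,3S)-3-{(3Z)-5-[(tert-butyldiphenylsilyl)oxy]-3-methylpent-3-en-1-yl}-2-methyloxiran-2-yl]propanenitrile | N#CCC[C@]1(C)O[C@H]1CC/C(C)=C\CO[Si](c2ccccc2)(c2ccccc2)C(C)(C)C | intermediate
9 | (4-carboxybutyl)triphenylphosphonium bromide | OC(=O)CCCC[P+](c1ccccc1)(c1ccccc1)c1ccccc1.[Br-] | starting material
10 | 1-[(tert-butyldimethylsilyl)oxy]propan-2-one | CC(=O)CO[Si](C)(C)C(C)(C)C | starting material
11 | sodium 5-(triphenylphosphoranylidene)pentanoate, the ylide (not isolated) | [Na+].[O-]C(=O)CCCC=P(c1ccccc1)(c1ccccc1)c1ccccc1 | intermediate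
12 | (5Z)-7-[(tert-butyldimethylsilyl)oxy]-6-methylhept-5-enoic acid | CC(C)(C)[Si](C)(C)OC/C(C)=C\CCCC(=O)O | intermediate
13 | dilithium enediolate of 12 (not isolated) | CC(C)(C)[Si](C)(C)OC/C(C)=C\CCC=C([O-])[O-].[Li+].[Li+] | intermediate
14 | (5Z)-2-bromo-7-[(tert-butyldimethylsilyl)oxy]-6-methylhept-5-enoic acid, racemic at C2 | CC(C)(C)[Si](C)(C)OC/C(C)=C\CCC(Br)C(=O)O | intermediate
15 | bromo hydroxy ester: 2-bromoheptenoate of the tertiary (C7) hydroxyl of the (4R,5S)-4,5-diol derived from 8, secondary C6–OH free, both epimers at CHBr (not isolated) | CC(C)(C)[Si](C)(C)OC/C(C)=C\CCC(Br)C(=O)O[C@](C)(CCC#N)[C@@H](O)CC/C(C)=C\CO[Si](c1ccccc1)(c1ccccc1)C(C)(C)C | intermediate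
16 | 3-[(2R,3S,5RS)-5-{(3Z)-5-[(tert-butyldimethylsilyl)oxy]-4-methylpent-3-en-1-yl}-3-{(3Z)-5-[(tert-butyldiphenylsilyl)oxy]-3-methylpent-3-en-1-yl}-2-methyl-6-oxo-1,4-dioxan-2-yl]propanenitrile | CC(C)(C)[Si](C)(C)OC/C(C)=C\CCC1O[C@@H](CC/C(C)=C\CO[Si](c2ccccc2)(c2ccccc2)C(C)(C)C)[C@@](C)(CCC#N)OC1=O | intermediate
17 | N-lithio ketimine of 18 at C10 (not isolated) | CC(C)(C)[Si](C)(C)OC/C(C)=C\CC[C@@]12O[C@@H](CC/C(C)=C\CO[Si](c3ccccc3)(c3ccccc3)C(C)(C)C)[C@@](C)(CCC1=N[Li])OC2=O | intermediate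
18 | (1R,5R,9S)-1-{(3Z)-5-[(tert-butyldimethylsilyl)oxy]-4-methylpent-3-en-1-yl}-9-{(3Z)-5-[(tert-butyldiphenylsilyl)oxy]-3-methylpent-3-en-1-yl}-5-methyl-6,8-dioxabicyclo[3.2.2]nonane-2,7-dione | CC(C)(C)[Si](C)(C)OC/C(C)=C\CC[C@@]12O[C@@H](CC/C(C)=C\CO[Si](c3ccccc3)(c3ccccc3)C(C)(C)C)[C@@](C)(CCC1=O)OC2=O | intermediate
19 | (1R,5R,9S)-9-{(3Z)-5-[(tert-butyldiphenylsilyl)oxy]-3-methylpent-3-en-1-yl}-1-[(3Z)-5-hydroxy-4-methylpent-3-en-1-yl]-5-methyl-6,8-dioxabicyclo[3.2.2]nonane-2,7-dione (not isolated) | OC/C(C)=C\CC[C@@]12O[C@@H](CC/C(C)=C\CO[Si](c3ccccc3)(c3ccccc3)C(C)(C)C)[C@@](C)(CCC1=O)OC2=O | intermediate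
20 | (2Z)-5-[(1R,5R,9S)-9-{(3Z)-5-[(tert-butyldiphenylsilyl)oxy]-3-methylpent-3-en-1-yl}-5-methyl-2,7-dioxo-6,8-dioxabicyclo[3.2.2]nonan-1-yl]-2-methylpent-2-en-1-yl acetate | CC(=O)OC/C(C)=C\CC[C@@]12O[C@@H](CC/C(C)=C\CO[Si](c3ccccc3)(c3ccccc3)C(C)(C)C)[C@@](C)(CCC1=O)OC2=O | intermediate
21 | (2Z)-5-[(1R,2S,5R,9S)-9-{(3Z)-5-[(tert-butyldiphenylsilyl)oxy]-3-methylpent-3-en-1-yl}-2-hydroxy-5-methyl-7-oxo-6,8-dioxabicyclo[3.2.2]nonan-1-yl]-2-methylpent-2-en-1-yl acetate | CC(=O)OC/C(C)=C\CC[C@@]12O[C@@H](CC/C(C)=C\CO[Si](c3ccccc3)(c3ccccc3)C(C)(C)C)[C@@](C)(CC[C@@H]1O)OC2=O | intermediate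
22 | CNP0174851.1, (2Z)-5-[(1R,2S,5R,9S)-2-hydroxy-9-[(3Z)-5-hydroxy-3-methylpent-3-en-1-yl]-5-methyl-7-oxo-6,8-dioxabicyclo[3.2.2]nonan-1-yl]-2-methylpent-2-en-1-yl acetate | CC(=O)OC/C(C)=C\CC[C@@]12O[C@@H](CC/C(C)=C\CO)[C@@](C)(CC[C@@H]1O)OC2=O | target

**Step count and risks**
Total steps: 12. Longest linear sequence: 10 (steps 1–5 and 8–12 from nerol); the bromo acid branch is 2 steps (6 and 7).

Step 8 (the proposed new annulation) is the most likely to fail. The acid may attack C6, stereospecificity at C7 may erode through a free cation, the cation may be captured by the 2,3-alkene, or the acyl group may migrate to the secondary oxygen before ring closure. The fallback uses known reactions only and sets out from 8. Dilute HClO4 in THF–water at 0 °C hydrolyses the epoxide by attack of water at the tertiary carbon with inversion to give the diol F1. NaH in THF–DMF at 0 °C then alkylates the secondary hydroxyl of the diol with 14 (Williamson ether synthesis) to give the hydroxy ether acid F2. Yamaguchi lactonization (2,4,6-trichlorobenzoyl chloride, Et3N, then DMAP, toluene) closes the dioxanone and the fallback comes back to the route at 16.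

Step 9 (bridging Thorpe–Ziegler closure) may fail if the hindered lactone enolate does not add to the nitrile or if intermolecular reactions win. The fallback changes the oxidation level at which the ring is closed and sets out from 16. Cp2Zr(H)Cl in THF reduces the nitrile to the N-zirconated aldimine, which is hydrolysed on wet silica to the aldehyde F3. A TiCl4/Bu3N direct intramolecular aldol addition (chelated titanium enolate, tolerant of enolizable aldehydes) closes the ring and sets C10 with the hydroxyl syn to the lactone carbonyl, giving the hydroxy lactone F4. PPTS in MeOH removes the TBS group to give the diol F5, and Ac2O in pyridine at 0 °C acetylates only the primary allylic hydroxyl. The fallback comes back to the route at 21, so steps 10 and 11 are replaced as well.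

Step 11 (CBS reduction) may give poor selectivity at C10, because the ketone is hindered and the two faces of the bicycle differ only modestly. The fallback sets out from 20 and replaces small-molecule hydride delivery by biocatalysis: an (S)-selective NADPH-dependent ketoreductase chosen from a screening panel, with glucose dehydrogenase and glucose for cofactor recycling, in phosphate buffer with DMSO at 30 °C. It comes back to the route at 21 and makes no new compound (F0).

**Further compounds**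
F1 | step 8 | (4R,5S,8Z)-10-[(tert-butyldiphenylsilyl)oxy]-4,5-dihydroxy-4,8-dimethyldec-8-enenitrile | O[C@@H](CC/C(C)=C\CO[Si](c1ccccc1)(c1ccccc1)C(C)(C)C)[C@@](C)(CCC#N)O
F2 | step 8 | (5Z)-7-[(tert-butyldimethylsilyl)oxy]-2-{[(2Z,6S,7R)-1-[(tert-butyldiphenylsilyl)oxy]-9-cyano-7-hydroxy-3,7-dimethylnon-2-en-6-yl]oxy}-6-methylhept-5-enoic acid (both epimers at C2) | CC(C)(C)[Si](C)(C)OC/C(C)=C\CCC(C(=O)O)O[C@@H](CC/C(C)=C\CO[Si](c1ccccc1)(c1ccccc1)C(C)(C)C)[C@@](C)(CCC#N)O
F3 | step 9 | 3-[(2R,3S,5RS)-5-{(3Z)-5-[(tert-butyldimethylsilyl)oxy]-4-methylpent-3-en-1-yl}-3-{(3Z)-5-[(tert-butyldiphenylsilyl)oxy]-3-methylpent-3-en-1-yl}-2-methyl-6-oxo-1,4-dioxan-2-yl]propanal | CC(C)(C)[Si](C)(C)OC/C(C)=C\CCC1O[C@@H](CC/C(C)=C\CO[Si](c2ccccc2)(c2ccccc2)C(C)(C)C)[C@@](C)(CCC=O)OC1=O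
F4 | step 9 | (1R,2S,5R,9S)-1-{(3Z)-5-[(tert-butyldimethylsilyl)oxy]-4-methylpent-3-en-1-yl}-9-{(3Z)-5-[(tert-butyldiphenylsilyl)oxy]-3-methylpent-3-en-1-yl}-2-hydroxy-5-methyl-6,8-dioxabicyclo[3.2.2]nonan-7-one | CC(C)(C)[Si](C)(C)OC/C(C)=C\CC[C@@]12O[C@@H](CC/C(C)=C\CO[Si](c3ccccc3)(c3ccccc3)C(C)(C)C)[C@@](C)(CC[C@@H]1O)OC2=O
F5 | step 9 | (1R,2S,5R,9S)-9-{(3Z)-5-[(tert-butyldiphenylsilyl)oxy]-3-methylpent-3-en-1-yl}-2-hydroxy-1-[(3Z)-5-hydroxy-4-methylpent-3-en-1-yl]-5-methyl-6,8-dioxabicyclo[3.2.2]nonan-7-one | OC/C(C)=C\CC[C@@]12O[C@@H](CC/C(C)=C\CO[Si](c3ccccc3)(c3ccccc3)C(C)(C)C)[C@@](C)(CC[C@@H]1O)OC2=O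
F0 | step 11 | none | none
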